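## The problem

Compound 21 is a flavone: the benzo ring A is fused to the pyran-4-one ring C along C4a–C8a, and ring B sits on C2. It has no stereocentre, so the difficulties are regiochemical and chemoselective. Ring A is substituted everywhere except C6 (C8a–O1, C8–OMe, C7–OH, C5–OH, C4a–C4). The 5,7-dihydroxy-8-methoxy pattern differs from the 6-methoxy isomer only in which of the two oxygens ortho to C4a becomes O1, so that oxygen must be singled out before ring C closes. Six oxygens must be told apart at the end: three methyl ethers (O3, O8, O3'), the prenyl ether at O4' and two free phenols; O3 can be methylated selectively only while O5 and O7 are masked. The aryl prenyl ether is the fragile group: it ionises in strong acid, undergoes Claisen rearrangement on strong heating, does not survive hydrogenation, is epoxidised by peracids and can be ionised by zerovalent palladium. The enabling feature is that C4 is a single carbonyl carbon between C4a and C3, while C2–C3 with ring B has the oxidation level of an arylacetylene and C2 is bound to O1, which is ortho to C4a. Ring C can therefore be assembled from an ortho-iodophenol, carbon monoxide and a terminal arylalkyne. Because the alkyne is terminal, C3 arrives as C–H; it is then the only vinylic hydrogen of the flavone, acidified by the neighbouring carbonyl, and its oxygen is introduced afterwards.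

## Retrosynthesis

**21 ⇒ 20.** The last bonds cut are the two acetal C–O bonds masking O5 and O7, leading to the bis(methoxymethyl) ether 20. Benzyl ethers are excluded because hydrogenolysis would not spare the prenyl group, and silyl ethers would be at risk in the hot amine, lithium amide and alkaline peroxide used earlier. MOM acetals tolerate all of these and leave in dilute acid. The skeleton is not simplified, but 20 has no acidic hydrogen, so everything before it can run under basic conditions. The forward step needs acid weak enough to leave the prenyl ether alone.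

**20 ⇒ 19 ⇒ 16.** The O3–CH3 bond and then the C3–O3 bond are cut, through flavonol 19 to the 3-unsubstituted flavone 16. In 19 the 3-hydroxyl is the only free one, so methylation needs no selectivity; after unmasking, O7 would react first. Cutting C3–O is preferred to carrying that oxygen through ring construction because it allows ring C to come from a terminal alkyne. It is viable because C3–H of 16 is the only vinylic hydrogen and lies next to the carbonyl. The forward oxygenation must use an oxidant that does not epoxidise the prenyl alkene.

**16 ⇒ 8 + 12 + 13.** C4a–C4, C4–C3 and O1–C2 are cut together, giving iodophenol 8, arylalkyne 12 and carbon monoxide 13. The neighbouring cuts are weaker. A diketone-type closure (O1–C2 and C2–C3 only) needs an acetophenone with the same fully differentiated ring A and more steps. An oxidative chalcone closure tends toward aurones when the position next to the ketone on ring A is substituted, as here. The three-bond cut is the most convergent: it leaves one hexasubstituted benzene, a two-step alkyne and a gas. The forward reaction must insert CO before the alkyne couples and must close six-membered, not five-membered. Regiochemistry in ring A cannot go wrong, since 8 has one free hydroxyl, ortho to iodine and next to the methoxy group.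

**8 ⇒ 7.** The C4a–I bond is cut, giving phenol 7. This saves carrying an aryl iodide through the hydrogenolysis that precedes it. Phenol 7 has two free ring positions; the forward iodination must take the one ortho to the hydroxyl (flanked by OH and one MOM ether) and not the one para to it (buttressed by two MOM ethers).

**7 ⇒ 6 ⇒ 5 ⇒ 3 ⇒ 2 ⇒ 1.** Successively cut are the benzyl–O bond (7 from 6), the O8–CH3 bond (6 from 5), the C8–O bond itself (5 from aldehyde 3 through formate 4, the formyl carbon being exchanged for oxygen), the benzyl ether (3 from 2) and two MOM groups (2 from 1). Aldehyde 1 already has the 1,3,5-oxygen pattern, and its formyl carbon marks the site of the fourth oxygen. Its chelation differentiates the hydroxyls without effort: the two that are alkylated become O5 and O7, the chelated one becomes O1, and the formyl-derived oxygen becomes the 8-methoxy group. The forward sequence needs an aryl-to-oxygen migration that the electron-rich ring favours.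

**12 ⇒ 11 ⇒ 9 + 10.** The terminal alkyne carbon is removed (one-carbon homologation of aldehyde 11), then the O4'–prenyl bond is cut to vanillin 9 and prenyl bromide 10. Putting the prenyl group on at the start, where there is one phenol, avoids any late selective prenylation among three hydroxyls. The price is that every later step must tolerate the prenyl ether.

## Roads not taken

**Alternative 1:** aryne insertion into a carboxylic acid. The cut is at C4a–C4 and C5–O; the acyl unit brings C4, C3 and the 3-methoxy group. In the forward step the aryne, released by fluoride from the ortho-silylaryl triflate A2, takes up methoxyacetic acid A3. The carboxylate oxygen adds at C5 (remote from the benzyloxy group) and the C4a anion captures the acyl group, giving the ortho-hydroxyaryl ketone A1.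
- Merits: the 3-methoxy group is built in, no CO or late organolithium step is needed, and aryne polarisation fixes the ring A pattern.
- Weak points: no ring closes. A2 is a hexasubstituted benzene with a silyl group, a triflate and three differently masked oxygens, which is harder to make than 8. In A1 the free hydroxyl is at C5, not C8a; closing ring C onto it would give the 6-methoxy series. A protecting-group exchange is therefore needed (and the benzyl group must go before the prenylated ring B arrives), followed by acylation with the ring B acid, acyl migration and cyclodehydration.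
- Comparison: this road is better in that C3 oxygenation never becomes a separate problem. The chosen plan sets against it a single step that forms three bonds and ring C from simpler pieces, and a shorter sequence even counting the two steps spent on O3.

**Alternative 2:** thermal acylketene fusion. The cut is at C4–C4a and O1–C2, with C4–C3 already present in the ketoester. The symmetric diol A4 and the α-methoxy β-ketoester A5 are heated without catalyst at about 220 °C. Loss of ethanol gives an acylketene that C-acylates the ring and cyclodehydrates to flavone A6.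
- Merits: this is the shortest access to a 3-methoxyflavone core. The two hydroxyls of A4 are equivalent, so regiochemistry is fixed by symmetry, and no metal, pressure or strong base is used.
- Weak points: the temperature excludes the prenyl ether (Claisen rearrangement), so ring B must carry a benzyl group. A6 then needs masking of the 7-hydroxyl, hydrogenolysis, prenylation of O4' in the presence of the chelated 5-hydroxyl, and unmasking. The α-alkoxy acylketene may also O-acylate or close in the coumarin sense, and an electron-rich diol must survive pyrolysis.
- Comparison: in steps to the ring system, and in needing no C3 oxygenation, this road is better. The chosen plan sets against it a catalytic ring closure at about 100 °C that tolerates the prenyl ether, so the side chain is carried from the start and no end-game protecting-group shuffle is needed.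

**Alternative 3:** samarium pinacol closure at C3–C4. The cut is the C3–C4 bond. The dialdehyde A7 (ring A aldehyde linked through O1 to an aryl(aryloxy)acetaldehyde) is treated with SmI2 (divalent samarium); ketyl coupling closes ring C as the racemic flavan-3,4-diol A8 (2,3-trans, 3,4-cis).
- Merits: both O3 and O4 arrive in the ring-forming step, the reaction runs at low temperature, and cis-diol selectivity is dependable.
- Weak points: three stereocentres are made and then erased. Reaching 21 needs oxidation at C4 and dehydrogenation across C2–C3 in the presence of a free 3-hydroxyl, the prenyl alkene and electron-rich rings. A ketyl next to an aryloxy-bearing carbon invites reductive cleavage of that C–O bond. A7 is itself laborious and configurationally labile.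
- Comparison: this road has the advantage of needing no carbanion chemistry on the finished flavone. The chosen plan sets against it direct arrival at the aromatic oxidation level, convergence and fewer steps.

Key step: step 9

Remark on the chemistry: carbon monoxide is treated as a commercial starting material and numbered (13) because its carbon becomes C4. MOM = methoxymethyl, prenyl = 3-methylbut-2-enyl; atoms are numbered as in the flavone (O1, C2, C3, C4, C4a, C5–C8, C8a; ring B primed).

## Route

Step 1
Reactants: 1 2,4,6-trihydroxybenzaldehyde
Product: 2 2-hydroxy-4,6-bis(methoxymethoxy)benzaldehyde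
Conditions: MOMCl (2.2 equiv), iPr2NEt, CH2Cl2, 0 °C to rt
Reagents that add atoms: chloromethyl methyl ether (MOMCl), COCCl
Why: O-Alkylation with an α-chloro ether under amine base; the 4-hydroxyl and one of the two equivalent ortho hydroxyls react, while the remaining ortho hydroxyl is hydrogen-bonded to the aldehyde and resists a third alkylation.

Step 2
Reactants: 2 2-hydroxy-4,6-bis(methoxymethoxy)benzaldehyde
Product: 3 2-(benzyloxy)-4,6-bis(methoxymethoxy)benzaldehyde
Conditions: BnBr, K2CO3, DMF, 50 °C
Reagents that add atoms: benzyl bromide, BrCc1ccccc1
Why: Williamson etherification of the chelated phenol; benzyl survives the peracid and methylation steps and is removed by hydrogenolysis before any iodine or prenyl group is present.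

Step 3
Reactants: 3 2-(benzyloxy)-4,6-bis(methoxymethoxy)benzaldehyde
Product: 5 2-(benzyloxy)-4,6-bis(methoxymethoxy)phenol, via 2-(benzyloxy)-4,6-bis(methoxymethoxy)phenyl formate 4 (not isolated)
Conditions: mCPBA, CH2Cl2, 0 °C to rt; then K2CO3, MeOH, rt
Reagents that add atoms: 3-chloroperoxybenzoic acid (mCPBA), OOC(=O)c1cccc(Cl)c1
Why: Baeyer–Villiger (Dakin-type) oxidation; the electron-rich trialkoxyaryl group migrates to oxygen to give formate 4, which mild methanolysis converts to the phenol whose oxygen becomes O8.

Step 4
Reactants: 5 2-(benzyloxy)-4,6-bis(methoxymethoxy)phenol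
Product: 6 1-(benzyloxy)-2-methoxy-3,5-bis(methoxymethoxy)benzene
Conditions: MeI, K2CO3, acetone, reflux
Reagents that add atoms: iodomethane, CI
Why: Williamson methylation of the only free hydroxyl fixes the future 8-methoxy group between the benzyloxy- and MOM-oxy-bearing carbons.

Step 5
Reactants: 6 1-(benzyloxy)-2-methoxy-3,5-bis(methoxymethoxy)benzene
Product: 7 2-methoxy-3,5-bis(methoxymethoxy)phenol
Conditions: H2 (1 atm), 10% Pd/C, EtOAc, rt
Reagents that add atoms: none
Why: Catalytic hydrogenolysis of the benzyl ether; MOM acetals and the methyl ether are inert, and the step precedes iodination because an aryl iodide would not survive it.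

Step 6
Reactants: 7 2-methoxy-3,5-bis(methoxymethoxy)phenol
Product: 8 2-iodo-6-methoxy-3,5-bis(methoxymethoxy)phenol
Conditions: I2 (1.0 equiv), NaHCO3, THF–H2O, 0 °C
Reagents that add atoms: iodine, II
Why: Electrophilic aromatic iodination through the phenoxide; the position ortho to the hydroxyl is flanked by OH and one MOM ether whereas the para position is buttressed by two MOM ethers, so the bulky electrophile should enter ortho, and one equivalent limits double iodination.

Step 7
Reactants: 9 vanillin (4-hydroxy-3-methoxybenzaldehyde), 10 prenyl bromide (1-bromo-3-methylbut-2-ene)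
Product: 11 3-methoxy-4-(3-methylbut-2-enyloxy)benzaldehyde
Conditions: K2CO3, DMF, rt
Reagents that add atoms: none
Why: Williamson O-alkylation of the single phenoxide by SN2 attack at the primary allylic carbon.

Step 8
Reactants: 11 3-methoxy-4-(3-methylbut-2-enyloxy)benzaldehyde
Product: 12 4-ethynyl-2-methoxy-1-(3-methylbut-2-enyloxy)benzene
Conditions: dimethyl (1-diazo-2-oxopropyl)phosphonate, K2CO3, MeOH, 0 °C to rt
Reagents that add atoms: dimethyl (1-diazo-2-oxopropyl)phosphonate (Ohira–Bestmann reagent), COP(=O)(OC)C(=[N+]=[N-])C(C)=O
Why: Seyferth–Gilbert homologation in the Ohira–Bestmann form converts the aldehyde into the terminal alkyne under carbonate in methanol, conditions that leave the prenyl ether untouched.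

Step 9
Reactants: 8 2-iodo-6-methoxy-3,5-bis(methoxymethoxy)phenol, 12 4-ethynyl-2-methoxy-1-(3-methylbut-2-enyloxy)benzene, 13 carbon monoxide
Product: 16 8-methoxy-5,7-bis(methoxymethoxy)-2-[3-methoxy-4-(3-methylbut-2-enyloxy)phenyl]chromen-4-one, via ortho-hydroxyaryl ynone 14 (not isolated), via diethylamino enaminone 15 (not isolated)
Conditions: PdCl2(PPh3)2 (5 mol %), CO (20 bar), Et2NH, 100 °C
Reagents that add atoms: none
Why: The divalent palladium precatalyst is reduced in the amine/CO medium to zerovalent palladium, which inserts into the C–I bond of 8; CO insertion gives the aroylpalladium iodide, and amine-assisted alkynyl transfer from 12 followed by reductive elimination forms C4a–C4 and C4–C3 in ynone 14. Diethylamine then adds to the ynone carbon bearing ring B to give enaminone 15, and the C8a hydroxyl displaces the amine by addition–elimination, forming O1–C2. The closest known reaction type is the palladium-catalysed carbonylative coupling of ortho-iodophenols with terminal arylacetylenes in a secondary amine, an established flavone synthesis. Ring C closes in the 6-endo mode, with oxygen attacking the alkyne-derived carbon remote from the carbonyl; no stereocentre is formed. The first selectivity needed is 6-endo over 5-exo closure (flavone, not aurone), secured by the secondary amine turning the ynone into the enaminone before the phenol attacks. The second is carbonylative over direct coupling, secured by CO pressure, by the absence of a copper co-catalyst and by the ready migration of the electron-rich aryl group to CO. Ring A regiochemistry is not in question because 8 has a single free hydroxyl, ortho to iodine and next to the methoxy group. The MOM and prenyl ethers are inert to the amine, and oxidative addition to the aryl iodide should be much faster than ionisation of the hindered prenyl ether.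

Step 10
Reactants: 16 8-methoxy-5,7-bis(methoxymethoxy)-2-[3-methoxy-4-(3-methylbut-2-enyloxy)phenyl]chromen-4-one
Product: 19 3-hydroxy-8-methoxy-5,7-bis(methoxymethoxy)-2-[3-methoxy-4-(3-methylbut-2-enyloxy)phenyl]chromen-4-one, via 3-lithioflavone 17 (not isolated), via lithium trimethoxyborate 18 (not isolated)
Conditions: LiN(iPr)2, THF, −78 °C; B(OMe)3, −78 to 0 °C; 30% H2O2, aq. NaOH, 0 °C
Reagents that add atoms: hydrogen peroxide, OO
Why: Deprotonation of the only vinylic C–H (C3, next to the carbonyl) by the hindered amide gives 17, borate capture gives 18, and alkaline peroxide triggers boron-to-oxygen migration, the known lithiation–boration–oxidation of flavones to flavonols; basic peroxide instead of a peracid spares the prenyl alkene, and the borate is added at −78 °C because the C3 anion can ring-open on warming.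

Step 11
Reactants: 19 3-hydroxy-8-methoxy-5,7-bis(methoxymethoxy)-2-[3-methoxy-4-(3-methylbut-2-enyloxy)phenyl]chromen-4-one
Product: 20 3,8-dimethoxy-5,7-bis(methoxymethoxy)-2-[3-methoxy-4-(3-methylbut-2-enyloxy)phenyl]chromen-4-one
Conditions: MeI, K2CO3, acetone, reflux
Reagents that add atoms: iodomethane, CI
Why: Williamson methylation of the only free hydroxyl; O5 and O7 are still masked, so the methyl group can go only to O3.

Step 12
Reactants: 20 3,8-dimethoxy-5,7-bis(methoxymethoxy)-2-[3-methoxy-4-(3-methylbut-2-enyloxy)phenyl]chromen-4-one
Product: 21 5,7-dihydroxy-3,8-dimethoxy-2-[3-methoxy-4-(3-methylbut-2-enyloxy)phenyl]chromen-4-one (5,7-dihydroxy-3,8,3'-trimethoxy-4'-prenyloxyflavone)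
Conditions: 3 M HCl (aq.), MeOH–THF, 40 °C
Reagents that add atoms: none
Why: Acid-catalysed acetal methanolysis; the peri 5-O-MOM group leaves readily with help from the C4 carbonyl and the 7-O-MOM group slightly more slowly, while the aryl prenyl ether, a far weaker base than an acetal oxygen, should survive dilute acid at this temperature.

## Compound list

1 | 2,4,6-trihydroxybenzaldehyde | O=Cc1c(O)cc(O)cc1O | starting material
2 | 2-hydroxy-4,6-bis(methoxymethoxy)benzaldehyde | COCOc1cc(O)c(C=O)c(OCOC)c1 | intermediate
3 | 2-(benzyloxy)-4,6-bis(methoxymethoxy)benzaldehyde | COCOc1cc(OCc2ccccc2)c(C=O)c(OCOC)c1 | intermediate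
4 | 2-(benzyloxy)-4,6-bis(methoxymethoxy)phenyl formate | COCOc1cc(OCc2ccccc2)c(OC=O)c(OCOC)c1 | intermediate
5 | 2-(benzyloxy)-4,6-bis(methoxymethoxy)phenol | COCOc1cc(OCc2ccccc2)c(O)c(OCOC)c1 | intermediate
6 | 1-(benzyloxy)-2-methoxy-3,5-bis(methoxymethoxy)benzene | COCOc1cc(OCc2ccccc2)c(OC)c(OCOC)c1 | intermediate
7 | 2-methoxy-3,5-bis(methoxymethoxy)phenol | COCOc1cc(O)c(OC)c(OCOC)c1 | intermediate
8 | 2-iodo-6-methoxy-3,5-bis(methoxymethoxy)phenol | COc1c(O)c(I)c(OCOC)cc1OCOC | intermediate
9 | vanillin (4-hydroxy-3-methoxybenzaldehyde) | COc1cc(C=O)ccc1O | starting material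
10 | prenyl bromide (1-bromo-3-methylbut-2-ene) | CC(C)=CCBr | starting material
11 | 3-methoxy-4-(3-methylbut-2-enyloxy)benzaldehyde | COc1cc(C=O)ccc1OCC=C(C)C | intermediate
12 | 4-ethynyl-2-methoxy-1-(3-methylbut-2-enyloxy)benzene | COc1cc(C#C)ccc1OCC=C(C)C | intermediate
13 | carbon monoxide | [C-]#[O+] | starting material
14 | 1-[2-hydroxy-3-methoxy-4,6-bis(methoxymethoxy)phenyl]-3-[3-methoxy-4-(3-methylbut-2-enyloxy)phenyl]prop-2-yn-1-one | COc1cc(C#CC(=O)c2c(O)c(OC)c(OCOC)cc2OCOC)ccc1OCC=C(C)C | intermediate
15 | (E)-3-(diethylamino)-1-[2-hydroxy-3-methoxy-4,6-bis(methoxymethoxy)phenyl]-3-[3-methoxy-4-(3-methylbut-2-enyloxy)phenyl]prop-2-en-1-one | CCN(CC)/C(c1ccc(OCC=C(C)C)c(OC)c1)=C/C(=O)c1c(O)c(OC)c(OCOC)cc1OCOC | intermediate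
16 | 8-methoxy-5,7-bis(methoxymethoxy)-2-[3-methoxy-4-(3-methylbut-2-enyloxy)phenyl]chromen-4-one | COc1cc(-c2cc(=O)c3c(OCOC)cc(OCOC)c(OC)c3o2)ccc1OCC=C(C)C | intermediate
17 | 3-lithio-8-methoxy-5,7-bis(methoxymethoxy)-2-[3-methoxy-4-(3-methylbut-2-enyloxy)phenyl]chromen-4-one | COc1cc(-c2oc3c(OC)c(OCOC)cc(OCOC)c3c(=O)c2[Li])ccc1OCC=C(C)C | intermediate
18 | lithium trimethoxy{8-methoxy-5,7-bis(methoxymethoxy)-2-[3-methoxy-4-(3-methylbut-2-enyloxy)phenyl]-4-oxochromen-3-yl}borate | [Li+].COc1cc(-c2oc3c(OC)c(OCOC)cc(OCOC)c3c(=O)c2[B-](OC)(OC)OC)ccc1OCC=C(C)C | intermediate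
19 | 3-hydroxy-8-methoxy-5,7-bis(methoxymethoxy)-2-[3-methoxy-4-(3-methylbut-2-enyloxy)phenyl]chromen-4-one | COc1cc(-c2oc3c(OC)c(OCOC)cc(OCOC)c3c(=O)c2O)ccc1OCC=C(C)C | intermediate
20 | 3,8-dimethoxy-5,7-bis(methoxymethoxy)-2-[3-methoxy-4-(3-methylbut-2-enyloxy)phenyl]chromen-4-one | COc1cc(-c2oc3c(OC)c(OCOC)cc(OCOC)c3c(=O)c2OC)ccc1OCC=C(C)C | intermediate
21 | 5,7-dihydroxy-3,8-dimethoxy-2-[3-methoxy-4-(3-methylbut-2-enyloxy)phenyl]chromen-4-one | COc1cc(-c2oc3c(OC)c(O)cc(O)c3c(=O)c2OC)ccc1OCC=C(C)C | target

## Step count and least certain steps

Total step count: 12. Longest linear sequence: 10 steps (steps 1–6 and 9–12, from 1); the alkyne branch adds steps 7 and 8.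

**Step 9 (key step).** The most likely failures are:
- coupling of the arylpalladium species with the alkyne before CO inserts, followed by cyclisation of the phenol onto the alkyne (benzofuran formation);
- capture of the aroylpalladium intermediate by diethylamine (aminocarbonylation);
- slow oxidative addition at the doubly ortho-substituted, electron-rich C–I bond, which leaves time for alkyne homocoupling and for ionisation of the prenyl ether by zerovalent palladium.

Fallback (sets out from 8, returns at 16): the domino is split into two stages with the phenol masked. Acetylation of 8 (Ac2O, pyridine) gives 2-iodo-6-methoxy-3,5-bis(methoxymethoxy)phenyl acetate F1. Carbonylative Sonogashira coupling of F1 with 12 and 13 near room temperature (PdCl2(PPh3)2, Et3N, THF, CO) gives 6-methoxy-3,5-bis(methoxymethoxy)-2-{3-[3-methoxy-4-(3-methylbut-2-enyloxy)phenyl]prop-2-ynoyl}phenyl acetate F2, which cannot cyclise and is isolated. Diethylamine in methanol then removes the acetate by aminolysis, adds to the ynone and closes ring C through 14 and 15 to give 16. The coupling can then be optimised at low temperature without the cyclisation, and the amine-controlled 6-endo closure is run without palladium.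

**Step 6.** The most likely failure is iodination at the position para to the hydroxyl (between the two MOM ethers), or at both free positions. The para-iodinated material has no hydroxyl next to iodine and cannot enter the annulation.

Fallback (sets out from 2, returns at 8): iodine is introduced at the chelated salicylaldehyde stage, where halogenation ortho to the hydrogen-bonded hydroxyl has close precedent in 2-hydroxy-4,6-dialkoxyaryl carbonyl compounds. The benzyl group is replaced by one that can be removed without hydrogen.
- N-Iodosuccinimide in DMF converts 2 into 2-hydroxy-3-iodo-4,6-bis(methoxymethoxy)benzaldehyde F3.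
- 4-Methoxybenzyl chloride and K2CO3 give 3-iodo-2-[(4-methoxybenzyl)oxy]-4,6-bis(methoxymethoxy)benzaldehyde F4.
- mCPBA gives 3-iodo-2-[(4-methoxybenzyl)oxy]-4,6-bis(methoxymethoxy)phenyl formate F5, and methanolysis (K2CO3, MeOH) gives 3-iodo-2-[(4-methoxybenzyl)oxy]-4,6-bis(methoxymethoxy)phenol F6.
- MeI and K2CO3 give 2-iodo-4-methoxy-3-[(4-methoxybenzyl)oxy]-1,5-bis(methoxymethoxy)benzene F7.
- Oxidative removal of the 4-methoxybenzyl group with DDQ in wet CH2Cl2 gives 8.

**Step 10.** The most likely failures are ring opening of the C3 anion to the ynone phenoxide before boron capture, proton abstraction elsewhere (C6 between the two MOM ethers, or the allylic O–CH2), and loss of the boron group by protonation before oxidation.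

Fallback (sets out from 16, returns at 21, replacing steps 10–12): the oxygen is introduced through an enolate generated by conjugate addition, without a carbanion. PhI(OAc)2 with KOH in methanol adds methoxide at C2 and oxidises the resulting enolate at C3, a known hypervalent-iodine oxidation of chromones and flavones. The expected product is racemic cis-2,4,4,8-tetramethoxy-5,7-bis(methoxymethoxy)-2-[3-methoxy-4-(3-methylbut-2-enyloxy)phenyl]chroman-3-ol F8 (2-methoxy and 3-hydroxy cis; the configuration has no consequence). NaH and MeI give racemic cis-2,3,4,4,8-pentamethoxy-5,7-bis(methoxymethoxy)-2-[3-methoxy-4-(3-methylbut-2-enyloxy)phenyl]chromane F9. Dilute HCl in aqueous methanol then hydrolyses the ketal, eliminates methanol across C2–C3 and removes both MOM groups, giving 21.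

**Step 12.** The most likely failure is acid-induced ionisation of the prenyl ether (loss or migration of the prenyl group) before the slower 7-O-MOM group has gone.

Fallback (sets out from 20, returns at 21): the acetals are exchanged for silyl ethers under non-protic conditions. Me3SiOTf with 2,2'-bipyridyl in CH2Cl2 converts both aryl MOM ethers into 3,8-dimethoxy-2-[3-methoxy-4-(3-methylbut-2-enyloxy)phenyl]-5,7-bis(trimethylsilyloxy)chromen-4-one F10, which water hydrolyses on work-up to 21 without exposure to mineral acid.

## Further compounds

F1 | step 9 | 2-iodo-6-methoxy-3,5-bis(methoxymethoxy)phenyl acetate | COc1c(OC(C)=O)c(I)c(OCOC)cc1OCOC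
F2 | step 9 | 6-methoxy-3,5-bis(methoxymethoxy)-2-{3-[3-methoxy-4-(3-methylbut-2-enyloxy)phenyl]prop-2-ynoyl}phenyl acetate | COc1cc(C#CC(=O)c2c(OC(C)=O)c(OC)c(OCOC)cc2OCOC)ccc1OCC=C(C)C
F3 | step 6 | 2-hydroxy-3-iodo-4,6-bis(methoxymethoxy)benzaldehyde | COCOc1cc(OCOC)c(I)c(O)c1C=O
F4 | step 6 | 3-iodo-2-[(4-methoxybenzyl)oxy]-4,6-bis(methoxymethoxy)benzaldehyde | COCOc1cc(OCOC)c(I)c(OCc2ccc(OC)cc2)c1C=O
F5 | step 6 | 3-iodo-2-[(4-methoxybenzyl)oxy]-4,6-bis(methoxymethoxy)phenyl formate | COCOc1cc(OCOC)c(I)c(OCc2ccc(OC)cc2)c1OC=O
F6 | step 6 | 3-iodo-2-[(4-methoxybenzyl)oxy]-4,6-bis(methoxymethoxy)phenol | COCOc1cc(OCOC)c(I)c(OCc2ccc(OC)cc2)c1O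
F7 | step 6 | 2-iodo-4-methoxy-3-[(4-methoxybenzyl)oxy]-1,5-bis(methoxymethoxy)benzene | COCOc1cc(OCOC)c(I)c(OCc2ccc(OC)cc2)c1OC
F8 | step 10 | racemic cis-2,4,4,8-tetramethoxy-5,7-bis(methoxymethoxy)-2-[3-methoxy-4-(3-methylbut-2-enyloxy)phenyl]chroman-3-ol (one enantiomer drawn) | CO[C@@]1(c3ccc(OCC=C(C)C)c(OC)c3)Oc2c(OC)c(OCOC)cc(OCOC)c2C(OC)(OC)[C@H]1O
F9 | step 10 | racemic cis-2,3,4,4,8-pentamethoxy-5,7-bis(methoxymethoxy)-2-[3-methoxy-4-(3-methylbut-2-enyloxy)phenyl]chromane (one enantiomer drawn) | CO[C@@]1(c3ccc(OCC=C(C)C)c(OC)c3)Oc2c(OC)c(OCOC)cc(OCOC)c2C(OC)(OC)[C@H]1OC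
F10 | step 12 | 3,8-dimethoxy-2-[3-methoxy-4-(3-methylbut-2-enyloxy)phenyl]-5,7-bis(trimethylsilyloxy)chromen-4-one | COc1cc(-c2oc3c(OC)c(O[Si](C)(C)C)cc(O[Si](C)(C)C)c3c(=O)c2OC)ccc1OCC=C(C)C
A1 | alternative 1 | 1-[2-(benzyloxy)-6-hydroxy-3-methoxy-4-(methoxymethoxy)phenyl]-2-methoxyethanone | COCC(=O)c1c(O)cc(OCOC)c(OC)c1OCc1ccccc1
A2 | alternative 1 | 2-(benzyloxy)-3-methoxy-4-(methoxymethoxy)-6-(trimethylsilyl)phenyl trifluoromethanesulfonate | COCOc1cc([Si](C)(C)C)c(OS(=O)(=O)C(F)(F)F)c(OCc2ccccc2)c1OC
A3 | alternative 1 | methoxyacetic acid | COCC(=O)O
A4 | alternative 2 | 5-(benzyloxy)-2-methoxybenzene-1,3-diol | COc1c(O)cc(OCc2ccccc2)cc1O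
A5 | alternative 2 | ethyl 3-[4-(benzyloxy)-3-methoxyphenyl]-2-methoxy-3-oxopropanoate | CCOC(=O)C(OC)C(=O)c1ccc(OCc2ccccc2)c(OC)c1
A6 | alternative 2 | 5-(benzyloxy)-2-[4-(benzyloxy)-3-methoxyphenyl]-7-hydroxy-3,8-dimethoxychromen-4-one | COc1cc(-c2oc3c(OC)c(O)cc(OCc4ccccc4)c3c(=O)c2OC)ccc1OCc1ccccc1
A7 | alternative 3 | racemic 2-[2-formyl-6-methoxy-3,5-bis(methoxymethoxy)phenoxy]-2-[3-methoxy-4-(3-methylbut-2-enyloxy)phenyl]acetaldehyde | O=CC(Oc1c(C=O)c(OCOC)cc(OCOC)c1OC)c1ccc(OCC=C(C)C)c(OC)c1
A8 | alternative 3 | racemic 2,3-trans-3,4-cis-8-methoxy-5,7-bis(methoxymethoxy)-2-[3-methoxy-4-(3-methylbut-2-enyloxy)phenyl]chromane-3,4-diol (one enantiomer drawn) | O[C@H]1[C@@H](O)c2c(OCOC)cc(OCOC)c(OC)c2O[C@@H]1c1ccc(OCC=C(C)C)c(OC)c1
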